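(The runs were generated by integration with constants of no real substance; the scatter is artificial.)

The green run ends at 8.00 min with 63% of left-handed product, more than the 50.0% of the charge that was left-handed substrate, so right-handed substrate has crossed over by way of the racemization catalyst.

| flask | left-handed substrate | right-handed substrate | reagent | racemization catalyst | precatalyst | remark | time |
|---|---|---|---|---|---|---|---|
| green | 0.050 M | 0.050 M | 0.20 M | 1 mM | 5 mM | run made earlier |  |
| teal | 0.20 M | 0.20 M | 0.20 M | 1 mM | 5 mM | run made earlier |  |
| ochre | 0.10 M | 0.10 M | 0.20 M | 1 mM | 2.5 mM | run made earlier |  |
| flask | 0.10 M | 0.10 M | 0.200 M | 1.0 mM | 5.0 mM |  | 6.0 min |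

| run | time / min | left-handed product / % | right-handed product / % |
|---|---|---|---|
| green | 0.833 | 50 | 27 |
| green | 2.50 | 61 | 38 |
| green | 5.00 | 63 | 35 |
| green | 8.00 | 63 | 37 |
| teal | 0.500 | 21 | 14 |
| teal | 1.33 | 30 | 18 |
| teal | 3.00 | 31 | 19 |
| teal | 8.00 | 32 | 18 |
| ochre | 2.00 | 44 | 26 |
| ochre | 4.00 | 53 | 32 |
| ochre | 5.00 | 52 | 33 |
| ochre | 8.00 | 56 | 34 |

(readings scatter by 1.5 percentage points)

- free catalyst is single-handed; left-handed substrate and right-handed substrate are mirror images of each other, charged as a racemate, each of them at the stated concentration
- what may be going on: reagent + free catalyst + left-handed substrate -> free catalyst + left-handed product; reagent + free catalyst + right-handed substrate -> free catalyst + right-handed product; left-handed substrate + racemization catalyst <-> right-handed substrate + racemization catalyst; reagent + racemization catalyst -> spent catalyst; precatalyst -> free catalyst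
- an excess is below zero if the other one leads

- left-handed product and right-handed product together, in percent of the left-handed substrate and right-handed substrate charged together, at 6.0 min
- excess of left-handed product over right-handed product in the product at 6.0 min
- whether the exchange between left-handed substrate and right-handed substrate keeps pace with the reaction: how far the product's excess at 6.0 min gets from its value without exchange to its value with instant exchange (above 80% keeps pace, below 20% hardly takes part, else lags behind)

The last readings of two runs give the part of the product that is left-handed, at very different conversions. Green ends at 100% of the charge. Teal, with reagent at 50.0% of its two substrates together, ends at 50.0%.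

green: 63% / (63% + 37%) = 63.0%

teal: 32% / (32% + 18%) = 64.0%

These differ by 1 percentage point, less than the scatter of 1.5 points on one reading. A part that holds across such a range of conversion says the two substrates stay level while they are consumed. Their mean is then the left share, the part of each turnover that gives left-handed product, 63.5%. As a selectivity factor this is 1.74.

Two rules follow; the first does without the yield, and the second has it as a factor:

excess = 2 × left share − 1 = 27.0%

left-handed product = left share × yield

The flask charges reagent at 100% of its two substrates together, and this reckoning puts its excess at 27.0%, with the exchange keeping pace.

The forecast gives a yield of 93% (90% to 96%), an excess of 25% (22% to 28%) and "keeps pace", on the ground that “the excess stays near 25 % regardless of conversion”. The excess reckoned here is higher by 2 points, inside the forecast's range.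

The flask gives a yield of 93.9%, an excess of 27.2%, and "keeps pace", 99% of the way to the excess with instant exchange.

    reagent + free catalyst + left-handed substrate → free catalyst + left-handed product (k = 58.0 /M²/s)
    reagent + free catalyst + right-handed substrate → free catalyst + right-handed product (k = 33.0 /M²/s)
    left-handed substrate + racemization catalyst ⇌ right-handed substrate + racemization catalyst, rate k3*[racemization catalyst]*[left-handed substrate] forward; the back reaction follows from the equilibrium constant (k = 2000 /M/s)
    reagent + racemization catalyst → spent catalyst (k = 0.180 /M/s)
    precatalyst → free catalyst (k = 0.110 /s)

At 0.471 min the flask's reaction uses left-handed substrate at 0.032 of the rate of its forward exchange. At 3.00 min the two substrates stand level in the flask, at 5.78% and 5.81%. The left share times the yield gives 59.6% of left-handed product, and the flask holds 59.7% at 6.00 min. A neighbour flask charged with 0.12 M of reagent reaches a yield of 59.7%, for which the left share gives 37.9%; that neighbour holds 38.0% of left-handed product at 6.00 min, with reagent, its limiting reagent, down to 0.0631%.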